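**Plan**

- Retrosynthesis: first the three MOM ethers and the C4 oxidation level are taken back (ketone to cis-alcohol, the stage at which C3 is fixed). Then O1–C8a and C4–C4a of ring C are cut together, giving a 2-aryl-3-hydroxypropanoate and a 3,5-dialkoxybenzyne. Last come the C5'–prenyl bond (Stille) and the aryl–C3–CO2Et framework (aryl-shift homologation of a benzaldehyde).
- Forward: ring B is bought as 3-bromo-4,5-dihydroxybenzaldehyde and elaborated to the hydroxy ester. Ring A is bought as phloroglucinol and turned into an o-silylaryl triflate. Ring C is closed last, onto ring A, by the aryne annulation.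
- Enabling feature: in ring A, C8a (bearing O1) and C4a (bearing the C4 carbonyl) are adjacent, and C4a is flanked by the C5 oxygen. O1 and C4 are 1,4-related along O1–C2–C3–C4. A 3-alkoxybenzyne therefore takes the C2 oxygen at the carbon remote from the alkoxy group and returns the carbanion to the ester carbon through a six-membered transition state.
- Stereochemistry: C3–H is alpha to the C4 ketone and benzylic to ring B, so it is labile to base. The annulation is run racemic, and C3 is then set by catalyst-controlled transfer hydrogenation with dynamic kinetic resolution to the cis-(3S,4S) alcohol. C4 is re-oxidised and the MOM groups are removed with acid.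

Key step: step 9

Assumption: phloroglucinol, 3-bromo-4,5-dihydroxybenzaldehyde, ethyl diazoacetate and tributyl(3-methylbut-2-en-1-yl)stannane are purchased; the C3 hydrogen of a 3-aryl-4-chromanone is taken to epimerise under fluoride or amine base, so material is carried racemic up to step 10.

**Route**

Step 1
Reactants: 1 phloroglucinol (benzene-1,3,5-triol)
Product: 2 3,5-bis(methoxymethoxy)phenol
Conditions: MOMCl (2 equiv), iPr2NEt, DMF, 0 °C to rt; chromatography
Reagents that add atoms: chloromethyl methyl ether (MOMCl), COCCl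
Why: Williamson-type O-alkylation of the phenoxide with MOMCl, where two equivalents should make the bis-ether the main component of a statistical mixture that is separable from the mono- and tris-ethers.

Step 2
Reactants: 2 3,5-bis(methoxymethoxy)phenol
Product: 3 2-bromo-3,5-bis(methoxymethoxy)phenol
Conditions: NBS (1 equiv), CH2Cl2, −78 °C
Reagents that add atoms: N-bromosuccinimide, O=C1CCC(=O)N1Br
Why: Electrophilic aromatic bromination of the activated phenol, expected ortho to the free hydroxyl (two equivalent positions, less hindered than C4 between the two OMOM groups), with low temperature to hold it at monobromination.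

Step 3
Reactants: 3 2-bromo-3,5-bis(methoxymethoxy)phenol
Product: 6 3,5-bis(methoxymethoxy)-2-(trimethylsilyl)phenyl trifluoromethanesulfonate, via aryl trimethylsilyl ether 4 (not isolated), via lithium 2-silylphenoxide 5 (not isolated)
Conditions: HMDS, THF, 70 °C, concentrate; n-BuLi, THF, −78 °C; Tf2O, −78 °C
Reagents that add atoms: hexamethyldisilazane, C[Si](C)(C)N[Si](C)(C)C; trifluoromethanesulfonic anhydride, O=S(=O)(OS(=O)(=O)C(F)(F)F)C(F)(F)F
Why: O-silylation followed by bromine–lithium exchange triggers a retro-Brook 1,3 O-to-C silyl shift to the phenoxide, which is triflated in the flask, the standard entry to o-silylaryl triflates.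

Step 4
Reactants: 7 3-bromo-4,5-dihydroxybenzaldehyde
Product: 8 3-bromo-5-hydroxy-4-methoxybenzaldehyde
Conditions: MeI (1.1 equiv), Li2CO3, DMF, 45 °C
Reagents that add atoms: iodomethane, CI
Why: Regioselective Williamson methylation of the more acidic 4-hydroxyl (para to the aldehyde, ortho to bromine) under weak-base conditions that form only the mono-phenoxide.

Step 5
Reactants: 8 3-bromo-5-hydroxy-4-methoxybenzaldehyde
Product: 9 3-bromo-4-methoxy-5-(methoxymethoxy)benzaldehyde
Conditions: MOMCl, iPr2NEt, CH2Cl2, 0 °C to rt
Reagents that add atoms: chloromethyl methyl ether (MOMCl), COCCl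
Why: Standard MOM protection of the remaining phenol, chosen because the acetal survives fluoride, amine base, hydride and the oxidant used later.

Step 6
Reactants: 9 3-bromo-4-methoxy-5-(methoxymethoxy)benzaldehyde
Product: 10 ethyl (Z)-2-[3-bromo-4-methoxy-5-(methoxymethoxy)phenyl]-3-hydroxyprop-2-enoate (enol form of the alpha-formyl ester)
Conditions: N2CHCO2Et (1.3 equiv), HBF4·OEt2 (10 mol %), CH2Cl2, −78 °C
Reagents that add atoms: ethyl diazoacetate, CCOC(=O)C=[N+]=[N-]
Why: Acid-catalysed addition of the diazo ester to the aldehyde followed by a 1,2-aryl shift with loss of N2 (aryl-migration homologation of aromatic aldehydes to 3-hydroxy-2-arylacrylates), the para-methoxy aryl group being expected to migrate in preference to hydride.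

Step 7
Reactants: 10 ethyl (Z)-2-[3-bromo-4-methoxy-5-(methoxymethoxy)phenyl]-3-hydroxyprop-2-enoate
Product: 11 ethyl 2-[3-bromo-4-methoxy-5-(methoxymethoxy)phenyl]-3-hydroxypropanoate (racemic)
Conditions: NaBH4, EtOH, 0 °C
Reagents that add atoms: none
Why: Borohydride reduction of the formyl tautomer of the beta-formyl ester, the ester being inert at 0 °C, gives the primary alcohol with a stereocentre that is racemic by design.

Step 8
Reactants: 11 ethyl 2-[3-bromo-4-methoxy-5-(methoxymethoxy)phenyl]-3-hydroxypropanoate
Product: 12 ethyl 3-hydroxy-2-[4-methoxy-3-(methoxymethoxy)-5-(3-methylbut-2-en-1-yl)phenyl]propanoate (racemic)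
Conditions: Bu3SnCH2CH=CMe2, Pd(PPh3)4 (5 mol %), DMF, 100 °C
Reagents that add atoms: tributyl(3-methylbut-2-en-1-yl)stannane, CCCC[Sn](CCCC)(CCCC)CC=C(C)C
Why: Stille coupling of the aryl bromide with the prenylstannane tolerates the free hydroxyl and the ester and should give the linear prenyl isomer by reductive elimination at the less substituted allyl terminus.

Step 9
Reactants: 12 ethyl 3-hydroxy-2-[4-methoxy-3-(methoxymethoxy)-5-(3-methylbut-2-en-1-yl)phenyl]propanoate; 6 3,5-bis(methoxymethoxy)-2-(trimethylsilyl)phenyl trifluoromethanesulfonate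
Product: 15 5,7-bis(methoxymethoxy)-3-[4-methoxy-3-(methoxymethoxy)-5-(3-methylbut-2-en-1-yl)phenyl]chroman-4-one (racemic), via 3,5-bis(methoxymethoxy)benzyne 13 (not isolated), via aryl cesium adduct 14 (not isolated)
Conditions: 6 (1.3 equiv, slow addition), CsF (4 equiv), THF, 65 °C
Reagents that add atoms: none
Why: Proposed new method: fluoride unmasks aryne 13 from 6, the fluoride-activated primary hydroxyl of 12 adds to the aryne carbon remote from the neighbouring OMOM group, and the aryl anion 14 so formed, ortho to the new ether oxygen, attacks the ester carbonyl four atoms away and expels ethoxide, so that O1–C8a and C4–C4a form in one operation. The closest known reaction type is the fluoride-mediated coupling of o-silylaryl triflates with methyl salicylates to xanthones (O-arylation followed by intramolecular acyl substitution), here extended from a phenol to an aliphatic beta-hydroxyl. Ring C closes by 6-exo-trig attack of the aryl carbanion on the ester C=O followed by loss of ethoxide. C3 is formed racemic on purpose, because its hydrogen is acidic under these conditions, so no stereocontrol is asked of this step. The selectivities needed are the regiochemistry of the aryne addition, secured by the OMOM group adjacent to the aryne carbon that becomes C4a (distortion and inductive stabilisation of the carbanion), and acyl capture over protonation of the aryl anion, favoured by aprotic THF, the six-membered transition state and slow addition of 6, which also limits arylation of the product enolate.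

Step 10
Reactants: 15 5,7-bis(methoxymethoxy)-3-[4-methoxy-3-(methoxymethoxy)-5-(3-methylbut-2-en-1-yl)phenyl]chroman-4-one (racemic)
Product: 16 (3S,4S)-5,7-bis(methoxymethoxy)-3-[4-methoxy-3-(methoxymethoxy)-5-(3-methylbut-2-en-1-yl)phenyl]chroman-4-ol (cis)
Conditions: RuCl[(S,S)-TsDPEN](p-cymene) (5 mol %), HCO2H/Et3N (2:5), EtOAc, 40 °C
Reagents that add atoms: none
Why: Asymmetric transfer hydrogenation of Noyori type under dynamic kinetic resolution, in which triethylamine equilibrates the C3 epimers through the enol while the (S,S)-catalyst reduces the 3S ketone faster and delivers hydride anti to the C3 aryl group, so that both C3 and C4 are set by the catalyst as the cis-(3S,4S) alcohol and the isolated prenyl alkene is left alone.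

Step 11
Reactants: 16 (3S,4S)-5,7-bis(methoxymethoxy)-3-[4-methoxy-3-(methoxymethoxy)-5-(3-methylbut-2-en-1-yl)phenyl]chroman-4-ol
Product: 17 (3S)-5,7-bis(methoxymethoxy)-3-[4-methoxy-3-(methoxymethoxy)-5-(3-methylbut-2-en-1-yl)phenyl]chroman-4-one
Conditions: DMP, NaHCO3, CH2Cl2, 0 °C to rt
Reagents that add atoms: none
Why: Dess–Martin oxidation with bicarbonate buffering returns the C4 ketone without amine base or free acid, so the C3 configuration set in step 10 should be retained and the electron-rich benzylic alcohol should not ionise.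

Step 12
Reactants: 17 (3S)-5,7-bis(methoxymethoxy)-3-[4-methoxy-3-(methoxymethoxy)-5-(3-methylbut-2-en-1-yl)phenyl]chroman-4-one
Product: 18 (3S)-5,7,3'-trihydroxy-4'-methoxy-5'-prenylisoflavanone (target)
Conditions: HCl (3 M aq)/MeOH, rt
Reagents that add atoms: none
Why: Acid-catalysed methanolysis of the three aryl MOM acetals is used because base would epimerise C3 through the enolate, whereas the hydrogen-bonded 5-hydroxy-4-ketone should enolise only slowly in dilute acid at room temperature, and the prenyl group has no ortho hydroxyl to cyclise onto.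

**Compound list**

1 | phloroglucinol (benzene-1,3,5-triol) | Oc1cc(O)cc(O)c1 | starting material
2 | 3,5-bis(methoxymethoxy)phenol | COCOc1cc(O)cc(OCOC)c1 | intermediate
3 | 2-bromo-3,5-bis(methoxymethoxy)phenol | COCOc1cc(O)c(Br)c(OCOC)c1 | intermediate
4 | [2-bromo-3,5-bis(methoxymethoxy)phenoxy]trimethylsilane | COCOc1cc(O[Si](C)(C)C)c(Br)c(OCOC)c1 | intermediate
5 | lithium 3,5-bis(methoxymethoxy)-2-(trimethylsilyl)phenoxide | COCOc1cc([O-])c([Si](C)(C)C)c(OCOC)c1.[Li+] | intermediate
6 | 3,5-bis(methoxymethoxy)-2-(trimethylsilyl)phenyl trifluoromethanesulfonate | COCOc1cc(OS(=O)(=O)C(F)(F)F)c([Si](C)(C)C)c(OCOC)c1 | intermediate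
7 | 3-bromo-4,5-dihydroxybenzaldehyde | O=Cc1cc(O)c(O)c(Br)c1 | starting material
8 | 3-bromo-5-hydroxy-4-methoxybenzaldehyde | COc1c(O)cc(C=O)cc1Br | intermediate
9 | 3-bromo-4-methoxy-5-(methoxymethoxy)benzaldehyde | COCOc1cc(C=O)cc(Br)c1OC | intermediate
10 | ethyl (Z)-2-[3-bromo-4-methoxy-5-(methoxymethoxy)phenyl]-3-hydroxyprop-2-enoate | CCOC(=O)/C(=C\O)c1cc(Br)c(OC)c(OCOC)c1 | intermediate
11 | ethyl 2-[3-bromo-4-methoxy-5-(methoxymethoxy)phenyl]-3-hydroxypropanoate (racemic) | CCOC(=O)C(CO)c1cc(Br)c(OC)c(OCOC)c1 | intermediate
12 | ethyl 3-hydroxy-2-[4-methoxy-3-(methoxymethoxy)-5-(3-methylbut-2-en-1-yl)phenyl]propanoate (racemic) | CCOC(=O)C(CO)c1cc(CC=C(C)C)c(OC)c(OCOC)c1 | intermediate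
13 | 3,5-bis(methoxymethoxy)benzyne | COCOC1=CC(OCOC)=CC#C1 | intermediate
14 | {2-[3-ethoxy-3-oxo-2-(4-methoxy-3-(methoxymethoxy)-5-prenylphenyl)propoxy]-4,6-bis(methoxymethoxy)phenyl}cesium | CCOC(=O)C(COc1cc(OCOC)cc(OCOC)c1[Cs])c1cc(CC=C(C)C)c(OC)c(OCOC)c1 | intermediate
15 | 5,7-bis(methoxymethoxy)-3-[4-methoxy-3-(methoxymethoxy)-5-(3-methylbut-2-en-1-yl)phenyl]chroman-4-one (racemic) | COCOc1cc(OCOC)c2C(=O)C(c3cc(CC=C(C)C)c(OC)c(OCOC)c3)COc2c1 | intermediate
16 | (3S,4S)-5,7-bis(methoxymethoxy)-3-[4-methoxy-3-(methoxymethoxy)-5-(3-methylbut-2-en-1-yl)phenyl]chroman-4-ol | COc1c(OCOC)cc([C@H]2COc3cc(OCOC)cc(OCOC)c3[C@H]2O)cc1CC=C(C)C | intermediate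
17 | (3S)-5,7-bis(methoxymethoxy)-3-[4-methoxy-3-(methoxymethoxy)-5-(3-methylbut-2-en-1-yl)phenyl]chroman-4-one | COc1c(OCOC)cc([C@H]2COc3cc(OCOC)cc(OCOC)c3C2=O)cc1CC=C(C)C | intermediate
18 | (3S)-5,7-dihydroxy-3-[3-hydroxy-4-methoxy-5-(3-methylbut-2-en-1-yl)phenyl]chroman-4-one | COc1c(O)cc([C@H]2COc3cc(O)cc(O)c3C2=O)cc1CC=C(C)C | target

**Count**

Total steps: 12. Longest linear sequence: 9 steps (steps 4 to 12, from 3-bromo-4,5-dihydroxybenzaldehyde); steps 1 to 3 form the convergent ring A branch.

**Steps most likely to fail, with fallbacks**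

Step 9 (proposed new method). The aryl anion may be protonated before it reaches the ester, leaving only O-arylation. The hydroxy ester may undergo base-induced beta-elimination or retro-aldol cleavage, and the product enolate may be arylated by excess aryne. The fallback uses known chemistry, sets out from 12 and returns at 15. Compound 12 is mesylated (MsCl, Et3N, CH2Cl2) to ethyl 2-[4-methoxy-3-(methoxymethoxy)-5-prenylphenyl]-3-(methylsulfonyloxy)propanoate F1. Elimination with DBU gives ethyl 2-[4-methoxy-3-(methoxymethoxy)-5-prenylphenyl]prop-2-enoate F2. Saponification (LiOH, THF/H2O) gives 2-[4-methoxy-3-(methoxymethoxy)-5-prenylphenyl]prop-2-enoic acid F3. F3 is then heated with 6 and CsF in THF at 125 °C in a sealed tube. This is the established insertion of an aryne into the C–O bond of a carboxylic acid: the carboxylate adds to aryne 13 at the carbon remote from OMOM and the acyl group shifts to the adjacent carbon. The resulting 1-[2-hydroxy-4,6-bis(methoxymethoxy)phenyl]-2-arylprop-2-en-1-one F4 is not isolated, because its phenoxide closes ring C by oxa-Michael addition to give 15.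

Step 10. Hydride transfer to the electron-rich C4 carbonyl, which is flanked by the C5 OMOM group, may be slow. Epimerisation at C3 may not keep pace with reduction, which would erode diastereo- and enantioselectivity. The very electron-rich benzylic alcohol may also ionise in the formate medium. The fallback sets out from 15 and returns at 17 without passing through the alcohol. Compound 15 is O-silylated (LiHMDS, then TMSCl, THF, −78 °C) to [5,7-bis(methoxymethoxy)-3-(4-methoxy-3-(methoxymethoxy)-5-prenylphenyl)-2H-chromen-4-yl]oxytrimethylsilane F5. F5 is then subjected to catalytic enantioselective protonation with a chiral BINOL-derived N-triflyl thiophosphoramide and phenol as the stoichiometric proton source in toluene. This reaction type is established for silyl enol ethers of 2-aryl cycloalkanones. The catalyst antipode is chosen to deliver 3S, giving 17 directly.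

Step 6. Hydride shift may compete with aryl shift and give the beta-keto ester, and the strong acid may cleave the MOM acetal. The fallback uses only basic conditions, sets out from 9 and returns at 11, bypassing 10. Addition of chloroform (CHCl3, DBU) to 9 gives 1-[3-bromo-4-methoxy-5-(methoxymethoxy)phenyl]-2,2,2-trichloroethanol F6. A Jocic-type reductive homologation (NaBH4, NaOH, t-BuOH, 55 °C) gives 2-[3-bromo-4-methoxy-5-(methoxymethoxy)phenyl]acetic acid F7. Esterification (EtI, K2CO3, DMF) gives ethyl 2-[3-bromo-4-methoxy-5-(methoxymethoxy)phenyl]acetate F8. Hydroxymethylation of F8 with paraformaldehyde (K2CO3 catalytic, DMSO, rt) gives 11.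

**Further compounds**

F1 | step 9 | ethyl 2-[4-methoxy-3-(methoxymethoxy)-5-(3-methylbut-2-en-1-yl)phenyl]-3-(methylsulfonyloxy)propanoate | CCOC(=O)C(COS(C)(=O)=O)c1cc(CC=C(C)C)c(OC)c(OCOC)c1
F2 | step 9 | ethyl 2-[4-methoxy-3-(methoxymethoxy)-5-(3-methylbut-2-en-1-yl)phenyl]prop-2-enoate | CCOC(=O)C(=C)c1cc(CC=C(C)C)c(OC)c(OCOC)c1
F3 | step 9 | 2-[4-methoxy-3-(methoxymethoxy)-5-(3-methylbut-2-en-1-yl)phenyl]prop-2-enoic acid | OC(=O)C(=C)c1cc(CC=C(C)C)c(OC)c(OCOC)c1
F4 | step 9 | 1-[2-hydroxy-4,6-bis(methoxymethoxy)phenyl]-2-[4-methoxy-3-(methoxymethoxy)-5-(3-methylbut-2-en-1-yl)phenyl]prop-2-en-1-one | C=C(C(=O)c1c(O)cc(OCOC)cc1OCOC)c1cc(CC=C(C)C)c(OC)c(OCOC)c1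
F5 | step 10 | [5,7-bis(methoxymethoxy)-3-(4-methoxy-3-(methoxymethoxy)-5-(3-methylbut-2-en-1-yl)phenyl)-2H-chromen-4-yl]oxytrimethylsilane | COCOc1cc(OCOC)c2C(O[Si](C)(C)C)=C(c3cc(CC=C(C)C)c(OC)c(OCOC)c3)COc2c1
F6 | step 6 | 1-[3-bromo-4-methoxy-5-(methoxymethoxy)phenyl]-2,2,2-trichloroethanol | OC(c1cc(Br)c(OC)c(OCOC)c1)C(Cl)(Cl)Cl
F7 | step 6 | 2-[3-bromo-4-methoxy-5-(methoxymethoxy)phenyl]acetic acid | OC(=O)Cc1cc(Br)c(OC)c(OCOC)c1
F8 | step 6 | ethyl 2-[3-bromo-4-methoxy-5-(methoxymethoxy)phenyl]acetate | CCOC(=O)Cc1cc(Br)c(OC)c(OCOC)c1
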